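**Retrosynthetic overview**

1. Target ⇒ C3–Cα bond: catalytic asymmetric Mukaiyama-type addition of the methyl propanoate silyl ketene acetal to a 1,2-dioxan-3-yl peroxycarbenium ion (new method; sets C3 and Cα).
2. 3-Methoxy-1,2-dioxane ⇒ tertiary hydroperoxide plus one-carbon homologation ⇒ H2O2 opening (inversion) of a 2,2-disubstituted oxetane.
3. Oxetane ⇒ key ring expansion of an enantioenriched oxirane by a sulfoxonium ylide; the oxirane comes from the methyl ketone (sets C6).
4. Methyl ketone ⇒ bicyclic tosylate ⇒ asymmetric polyene cyclisation of a (3Z,7E)-homofarnesyl tosylate (sets the three decalin centres).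
5. Triene ⇒ two alkyne carbometalations of C3–C6 pieces. Ring order: ring A then ring B (one step), oxirane → oxetane (transient), 1,2-dioxane last.

Assumption: the SMILES is read as methyl (2S)-2-[(3S,6S)-6-methyl-6-(2-Dec-ethyl)-1,2-dioxan-3-yl]propanoate, where Dec = (1S,4aR,8aR)-2,5,5,8a-tetramethyl-1,4,4a,5,6,7,8,8a-octahydronaphthalen-1-yl (trans-fused, side chain anti to the angular methyl); the α-methyl and the C3–O bond are anti, and the two carbon chains on the dioxane are cis.

**Route**

Step 1
Reactants: 1 5-bromo-2-methylpent-2-ene; 2 pent-3-yn-1-ol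
Product: 4 (3E)-4,8-dimethylnona-3,7-dien-1-ol (homogeraniol), via (4-methylpent-3-en-1-yl)magnesium bromide 3 (not isolated)
Conditions: 1, Mg, THF, rt (gives 3, 2.5 equiv); 2, Fe(acac)3 (10 mol %), THF, 0 °C → rt; aq. NH4Cl
Reagents that add atoms: none
Why: Iron-catalysed, alkoxide-directed syn-carbomagnesiation of the homopropargylic alcohol puts the alkyl group on the alkyne carbon remote from oxygen and magnesium on the proximal one (five-membered chelate), so protonation gives only the E-trisubstituted alkene.

Step 2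
Reactants: 4
Product: 5 (6E)-9-bromo-2,6-dimethylnona-2,6-diene (homogeranyl bromide)
Conditions: CBr4, PPh3, CH2Cl2, 0 °C
Reagents that add atoms: carbon tetrabromide BrC(Br)(Br)Br
Why: Appel bromination of a primary homoallylic alcohol (SN2 on the alkoxyphosphonium ion) leaves the alkene geometry untouched.

Step 3
Reactants: 5; 6 propyne; 7 oxirane
Product: 11 (3Z,7E)-4,8,12-trimethyltrideca-3,7,11-trien-1-yl 4-methylbenzenesulfonate, via homogeranylmagnesium bromide 8 (not isolated), via Z-alkenylcopper 9 (not isolated), via bromomagnesium homofarnesolate 10 (not isolated)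
Conditions: 5, Mg, THF; CuBr·SMe2 (1.0 equiv), Et2O–Me2S, −45 °C; 6, −25 °C; 7, −25 → 0 °C; TsCl, DMAP (cat.), 0 °C → rt
Reagents that add atoms: 4-methylbenzenesulfonyl chloride Cc1ccc(cc1)S(Cl)(=O)=O
Why: Normant carbocupration adds the alkylcopper syn across propyne (alkyl to the internal carbon), opening of oxirane with retention then fixes the Z (neryl-type) trisubstituted alkene, and in-flask sulfonylation gives a chain end that cannot trap the cations of step 4.

Step 4
Reactants: 11
Product: 12 2-Dec-ethyl 4-methylbenzenesulfonate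
Conditions: IDPi Brønsted acid (3 mol %, the catalyst that gives the ambrox skeleton from (3E,7E)-homofarnesol, taken as whichever antipode delivers the (1S,4aR,8aR) product), (CF3)3COH, −40 °C; Et3N
Reagents that add atoms: none
Why: Catalytic asymmetric proton-initiated polyene cyclisation (Stork–Eschenmoser chair–chair course): the confined chiral anion controls the face of protonation of the terminal alkene and so C4a (R) and C8a (R), the 7E alkene gives the trans ring fusion, the 3Z alkene puts the side chain axial at C1 (S) anti to the angular methyl, and loss of the axial C3 proton gives the trisubstituted ring B alkene, rings A and B forming in that order.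

Step 5
Reactants: 12; 13 ethoxyethene
Product: 17 4-Dec-butan-2-one, via (1-ethoxyethenyl)lithium 14 (not isolated), via lithium bis(1-ethoxyethenyl)cuprate 15 (not isolated), via 2-ethoxyalkene 16 (not isolated)
Conditions: 13, t-BuLi, THF, −78 → 0 °C; CuI (0.5 equiv), −40 °C; 12, −40 → 0 °C; 1 M HCl, THF, rt
Reagents that add atoms: water O
Why: Nucleophilic acylation: SN2 displacement of the primary tosylate by the α-alkoxyvinyl cuprate (acetyl anion equivalent) and acid hydrolysis of the enol ether give the methyl ketone without touching a stereocentre.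

Step 6
Reactants: 17
Product: 19 (2R)-2-methyl-2-(2-Dec-ethyl)oxetane, via R-configured oxirane 18 (not isolated)
Conditions: Me3S(O)I, NaH (gives Me2S(O)=CH2, 1.2 equiv), LaLi3[(R)-binaphtholate]3 (5 mol %), (2,4,6-(MeO)3C6H2)3P=O (5 mol %), 5 Å MS, THF, rt; then Me2S(O)=CH2 (2 equiv), 45 °C, 72 h
Reagents that add atoms: trimethylsulfoxonium iodide C[S+](C)(C)=O.[I-]
Why: Key step: catalytic asymmetric Corey–Chaykovsky epoxidation of the methyl ketone (the La/Li catalyst tells methyl from CH2CH2R and delivers CH2 to the Si face, setting the quaternary carbon as R; use the mirror-image catalyst if the sense is opposite) is followed by ring expansion of the oxirane to the oxetane, in which the ylide opens the epoxide at CH2 and the alkoxide closes on the sulfoxonium carbon, so the tertiary C–O bond is never broken (retention) and the chiral catalyst expands the major epimer faster.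

Step 7
Reactants: 19
Product: 20 (3S)-3-hydroperoxy-3-methyl-5-Dec-pentan-1-ol
Conditions: H2O2 (anhydrous, Et2O, 5 equiv), Me3SiOTf (0.2 equiv), Et2O, −78 → −20 °C
Reagents that add atoms: hydrogen peroxide OO
Why: Lewis-acid-promoted oxetane perhydrolysis: H2O2 attacks the tertiary carbon of the activated four-membered ring from the rear in an SN2-like, strain-releasing opening, giving the tertiary hydroperoxide with inversion (S), while the trisubstituted ring alkene is inert at this temperature.

Step 8
Reactants: 20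
Product: 21 (3S)-3-[(2-methoxypropan-2-yl)peroxy]-3-methyl-5-Dec-pentan-1-ol
Conditions: 2-methoxypropene (1.1 equiv), PPTS (2 mol %), CH2Cl2, −20 °C
Reagents that add atoms: 2-methoxypropene COC(C)=C
Why: Acid-catalysed addition of the hydroperoxide (the more nucleophilic hydroxyl, α-effect) to the enol ether gives the monoperoxyketal, which masks OOH during oxidation and olefination.

Step 9
Reactants: 21
Product: 22 (3S)-3-[(2-methoxypropan-2-yl)peroxy]-3-methyl-5-Dec-pentanal
Conditions: Dess–Martin periodinane, NaHCO3, CH2Cl2, 0 °C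
Reagents that add atoms: none
Why: Dess–Martin oxidation of the primary alcohol under buffered, non-basic conditions avoids β-elimination of the peroxide from the β-peroxy aldehyde.

Step 10
Reactants: 22
Product: 24 (6S)-3-methoxy-6-methyl-6-(2-Dec-ethyl)-1,2-dioxane (both C3 epimers), via methyl enol ether 23 (not isolated)
Conditions: MeOCH2PPh3Cl, KN(SiMe3)2, THF, −78 °C; 22, −78 → −30 °C; then CSA (0.2 equiv), MeOH, 0 °C → rt
Reagents that add atoms: (methoxymethyl)triphenylphosphonium chloride COC[P+](c1ccccc1)(c1ccccc1)c1ccccc1.[Cl-]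
Why: Wittig methoxymethylenation adds the missing ring carbon (C3) at the aldehyde oxidation level, then acid in methanol removes the peroxyketal and protonates the enol ether so that the freed tertiary hydroperoxide closes the six-membered cyclic peroxyacetal (both C3 epimers converge in step 12).

Step 11
Reactants: 25 methyl propanoate
Product: 27 {[(1E)-1-methoxyprop-1-en-1-yl]oxy}trimethylsilane, via lithium E-enolate 26 (not isolated)
Conditions: LiN(i-Pr)2, THF, −78 °C; Me3SiCl, −78 °C → rt; distillation
Reagents that add atoms: chlorotrimethylsilane C[Si](C)(C)Cl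
Why: Kinetic ester enolisation in THF (Ireland model) gives the enolate with methyl trans to O–Li, and O-silylation gives the E-silyl ketene acetal.

Step 12
Reactants: 24; 27
Product: 28 methyl (2S)-2-[(3S,6S)-6-methyl-6-(2-Dec-ethyl)-1,2-dioxan-3-yl]propanoate (target)
Conditions: IDPi (3 mol %, the enantiomer that leaves the Re face of C3 open), toluene, −78 → −60 °C
Reagents that add atoms: none
Why: Proposed new method: the silylated IDPi (formed in situ from the acid and 27) abstracts the methoxy group of 24 to give a cyclic peroxycarbenium ion held as a contact ion pair inside the confined chiral imidodiphosphorimidate anion; because C6 (methyl versus CH2CH2R) gives no useful substrate bias, the anion alone decides that the Re face of C3 is attacked (3S), and an open antiperiplanar transition state with the OSiMe3 group of the E-ketene acetal under the small C3–H and the α-methyl over the ring sets Cα as 2S (2,3-anti), silyl transfer then regenerating the silylium catalyst; closest known reactions are IDPi/silylium-catalysed Mukaiyama-type additions of silyl ketene acetals to cyclic aliphatic oxocarbenium ions from lactol acetals, and achiral Lewis-acid (TiCl4, SnCl4, Me3SiOTf) additions of silyl ketene acetals to 3-alkoxy-1,2-dioxolane and 1,2-dioxane peroxycarbenium ions.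

**Compound list**

1 | 5-bromo-2-methylpent-2-ene | CC(C)=CCCBr | starting material
2 | pent-3-yn-1-ol | CC#CCCO | starting material
3 | (4-methylpent-3-en-1-yl)magnesium bromide | CC(C)=CCC[Mg]Br | intermediate
4 | (3E)-4,8-dimethylnona-3,7-dien-1-ol | CC(C)=CCC/C(C)=C/CCO | intermediate
5 | (6E)-9-bromo-2,6-dimethylnona-2,6-diene | CC(C)=CCC/C(C)=C/CCBr | intermediate
6 | propyne | CC#C | starting material
7 | oxirane | C1CO1 | starting material
8 | [(3E)-4,8-dimethylnona-3,7-dien-1-yl]magnesium bromide | CC(C)=CCC/C(C)=C/CC[Mg]Br | intermediate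
9 | [(1Z,5E)-2,6,10-trimethylundeca-1,5,9-trien-1-yl]copper | CC(C)=CCC/C(C)=C/CC/C(C)=C\[Cu] | intermediate
10 | bromomagnesium (3Z,7E)-4,8,12-trimethyltrideca-3,7,11-trien-1-olate | CC(C)=CCC/C(C)=C/CC/C(C)=C\CCO[Mg]Br | intermediate
11 | (3Z,7E)-4,8,12-trimethyltrideca-3,7,11-trien-1-yl 4-methylbenzenesulfonate | CC(C)=CCC/C(C)=C/CC/C(C)=C\CCOS(=O)(=O)c1ccc(C)cc1 | intermediate
12 | 2-[(1S,4aR,8aR)-2,5,5,8a-tetramethyl-1,4,4a,5,6,7,8,8a-octahydronaphthalen-1-yl]ethyl 4-methylbenzenesulfonate | Cc1ccc(cc1)S(=O)(=O)OCC[C@H]1C(C)=CC[C@@H]2C(C)(C)CCC[C@]21C | intermediate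
13 | ethoxyethene | C=COCC | starting material
14 | (1-ethoxyethenyl)lithium | [Li]C(=C)OCC | intermediate
15 | lithium bis(1-ethoxyethenyl)cuprate | [Li+].C=C(OCC)[Cu-]C(=C)OCC | intermediate
16 | (1S,4aR,8aR)-1-(3-ethoxybut-3-en-1-yl)-2,5,5,8a-tetramethyl-1,4,4a,5,6,7,8,8a-octahydronaphthalene | C=C(OCC)CC[C@H]1C(C)=CC[C@@H]2C(C)(C)CCC[C@]21C | intermediate
17 | 4-[(1S,4aR,8aR)-2,5,5,8a-tetramethyl-1,4,4a,5,6,7,8,8a-octahydronaphthalen-1-yl]butan-2-one | CC(=O)CC[C@H]1C(C)=CC[C@@H]2C(C)(C)CCC[C@]21C | intermediate
18 | (2R)-2-methyl-2-(2-Dec-ethyl)oxirane | O1C[C@@]1(C)CC[C@H]2C(C)=CC[C@@H]3C(C)(C)CCC[C@]32C | intermediate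
19 | (2R)-2-methyl-2-(2-Dec-ethyl)oxetane | O1CC[C@@]1(C)CC[C@H]2C(C)=CC[C@@H]3C(C)(C)CCC[C@]32C | intermediate
20 | (3S)-3-hydroperoxy-3-methyl-5-Dec-pentan-1-ol | OCC[C@](C)(CC[C@H]1C(C)=CC[C@@H]2C(C)(C)CCC[C@]21C)OO | intermediate
21 | (3S)-3-[(2-methoxypropan-2-yl)peroxy]-3-methyl-5-Dec-pentan-1-ol | OCC[C@](C)(CC[C@H]1C(C)=CC[C@@H]2C(C)(C)CCC[C@]21C)OOC(C)(C)OC | intermediate
22 | (3S)-3-[(2-methoxypropan-2-yl)peroxy]-3-methyl-5-Dec-pentanal | O=CC[C@](C)(CC[C@H]1C(C)=CC[C@@H]2C(C)(C)CCC[C@]21C)OOC(C)(C)OC | intermediate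
23 | (4S)-1-methoxy-4-[(2-methoxypropan-2-yl)peroxy]-4-methyl-6-Dec-hex-1-ene (E/Z mixture) | COC=CC[C@](C)(CC[C@H]1C(C)=CC[C@@H]2C(C)(C)CCC[C@]21C)OOC(C)(C)OC | intermediate
24 | (6S)-3-methoxy-6-methyl-6-(2-Dec-ethyl)-1,2-dioxane (C3 epimers) | COC1CC[C@](C)(CC[C@H]2C(C)=CC[C@@H]3C(C)(C)CCC[C@]32C)OO1 | intermediate
25 | methyl propanoate | CCC(=O)OC | starting material
26 | lithium (1Z)-1-methoxyprop-1-en-1-olate | C/C=C(\OC)O[Li] | intermediate
27 | {[(1E)-1-methoxyprop-1-en-1-yl]oxy}trimethylsilane | C/C=C(\OC)O[Si](C)(C)C | intermediate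
28 | methyl (2S)-2-[(3S,6S)-6-methyl-6-{2-[(1S,4aR,8aR)-2,5,5,8a-tetramethyl-1,4,4a,5,6,7,8,8a-octahydronaphthalen-1-yl]ethyl}-1,2-dioxan-3-yl]propanoate | COC(=O)[C@@H](C)[C@@H]1CC[C@](C)(CC[C@H]2C(C)=CC[C@@H]3C(C)(C)CCC[C@]32C)OO1 | target

**Step count and risks**

Total steps: 12 (11 on the main line, 1 for the ketene acetal). Longest linear sequence: 11 (steps 1–10, then 12).

Steps most likely to fail:

Step 4 (asymmetric polyene cyclisation). Neither the enantiomer ratio nor the position of the ring B double bond (endocyclic versus exocyclic or tetrasubstituted) is proven for a tosylate-terminated Z,E-triene that ends by proton loss. Fallback, setting out from 11 and coming back at 12: cyclise 11 with the achiral superacid FSO3H in 2-nitropropane at −78 °C, which follows the same chair–chair course and gives 12 as a racemate with its mirror image 2-[(1R,4aS,8aS)-2,5,5,8a-tetramethyl-1,4,4a,5,6,7,8,8a-octahydronaphthalen-1-yl]ethyl 4-methylbenzenesulfonate F1. The enantiomers are then separated by preparative chromatography on a chiral stationary phase (the arenesulfonate gives UV detection) and only 12 is carried on, so resolution replaces asymmetric catalysis.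

Step 10 (Wittig on the β-peroxy aldehyde and ring closure). The basic ylide may eliminate the peroxide from 22 before olefination. Fallback, setting out from 21 and coming back at 24, avoiding any β-peroxy carbonyl compound: tosylate the primary alcohol of 21 (TsCl, pyridine) to (3S)-3-[(2-methoxypropan-2-yl)peroxy]-3-methyl-5-Dec-pentyl 4-methylbenzenesulfonate F2. Alkylate the sodium salt of methyl (methylsulfinyl)methyl sulfide (NaH, THF) with F2 to give the dithioacetal S-oxide (1S,4aR,8aR)-1-[(3S)-3-[(2-methoxypropan-2-yl)peroxy]-3-methyl-6-(methylsulfanyl)-6-(methylsulfinyl)hexyl]-2,5,5,8a-tetramethyl-1,4,4a,5,6,7,8,8a-octahydronaphthalene F3. Acid methanolysis (CSA, MeOH) then unmasks the aldehyde oxidation level, removes the peroxyketal and closes the ring to 24.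

Step 12 (the proposed new method). The peroxide may not tolerate the silylium catalyst, or face and syn/anti control may be insufficient. Fallback with known chemistry, setting out from 24 and coming back at 28: hydrolyse the methyl peroxyacetal (AcOH, H2O, THF) to the lactol (6S)-6-methyl-6-(2-Dec-ethyl)-1,2-dioxan-3-ol F4. Open it with the stabilised ylide methyl 2-(triphenylphosphoranylidene)propanoate to the hydroperoxy enoate methyl (2E,6R)-6-hydroperoxy-2,6-dimethyl-8-Dec-oct-2-enoate F5 (same spatial arrangement at the peroxide carbon; the descriptor changes only by priority). Close the ring by base-mediated intramolecular oxa-Michael addition (Et2NH, CF3CH2OH), the established route to this class of cyclic peroxides. This gives the C2/C3 diastereomers, from which 28 is separated by HPLC.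

**Further compounds**

F1 | step 4 | 2-[(1R,4aS,8aS)-2,5,5,8a-tetramethyl-1,4,4a,5,6,7,8,8a-octahydronaphthalen-1-yl]ethyl 4-methylbenzenesulfonate | Cc1ccc(cc1)S(=O)(=O)OCC[C@@H]1C(C)=CC[C@H]2C(C)(C)CCC[C@@]21C
F2 | step 10 | (3S)-3-[(2-methoxypropan-2-yl)peroxy]-3-methyl-5-Dec-pentyl 4-methylbenzenesulfonate | Cc1ccc(cc1)S(=O)(=O)OCC[C@](C)(CC[C@H]1C(C)=CC[C@@H]2C(C)(C)CCC[C@]21C)OOC(C)(C)OC
F3 | step 10 | (1S,4aR,8aR)-1-[(3S)-3-[(2-methoxypropan-2-yl)peroxy]-3-methyl-6-(methylsulfanyl)-6-(methylsulfinyl)hexyl]-2,5,5,8a-tetramethyl-1,4,4a,5,6,7,8,8a-octahydronaphthalene | CSC(S(C)=O)CC[C@](C)(CC[C@H]1C(C)=CC[C@@H]2C(C)(C)CCC[C@]21C)OOC(C)(C)OC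
F4 | step 12 | (6S)-6-methyl-6-(2-Dec-ethyl)-1,2-dioxan-3-ol | OC1CC[C@](C)(CC[C@H]2C(C)=CC[C@@H]3C(C)(C)CCC[C@]32C)OO1
F5 | step 12 | methyl (2E,6R)-6-hydroperoxy-2,6-dimethyl-8-Dec-oct-2-enoate | COC(=O)/C(C)=C/CC[C@](C)(CC[C@H]1C(C)=CC[C@@H]2C(C)(C)CCC[C@]21C)OO
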